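**Plan**
Cuts: (a) the two C–CH2 bonds of the methylene bridge between C5 of the benzofuran and C3 of the pyrone; (b) C6–O and C7–C(=O), taken together; (c) O1–C2 and C3–C3a of the dihydrofuran ring.
Enabling feature: on the benzene ring of the dihydrobenzofuran, C7 carries the 2-methylbutanoyl group between C7a–O1 and the C6 hydroxyl. This vicinal hydroxyl/acyl pair corresponds to one carboxylic acid added across a C6≡C7 aryne, and O1 beside the triple bond fixes the orientation.
Forward: C-prenylation of phloroglucinol, epoxidation and 5-exo closure of the dihydrofuran ring, C7 bromination, dehydration, retro-Brook shift with triflation, aryne acylation and MOM removal. The pyrone ring is built separately and joined last through formaldehyde.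
Stereochemistry: (S)-C2 comes from a Shi epoxidation (R epoxide, inverted on ring closure). The (S) side-chain centre is bought as (S)-2-methylbutanoic acid.

Key step: step 12

Assumption: paraformaldehyde is entered as monomeric formaldehyde 30. Compound 26 is drawn as its Z isomer, although its geometry has no bearing on step 15.

**Step 1**
Reactants: 1 phloroglucinol; 2 prenyl bromide
Product: 3 2-(3-methylbut-2-en-1-yl)benzene-1,3,5-triol
Conditions: KOH (1 equiv), H2O, 0 °C → rt; 1 in threefold excess
Reagents that add atoms: none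
Why: In water the ambident phloroglucinol anion reacts with the soft allylic bromide at carbon (SN2 C-alkylation of a phenolate), the three ring CH positions are equivalent, and the excess of 1 holds back a second prenylation.

**Step 2**
Reactants: 3 2-(3-methylbut-2-en-1-yl)benzene-1,3,5-triol
Product: 4 1,3,5-tris(tert-butyldimethylsilyloxy)-2-(3-methylbut-2-en-1-yl)benzene
Conditions: TBSCl, imidazole, DMF, rt
Reagents that add atoms: TBSCl, CC(C)(C)[Si](C)(C)Cl
Why: Imidazole-promoted silylation masks the three oxidation-prone phenols with groups that survive the basic peroxymonosulfate medium and leave again under fluoride.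

**Step 3**
Reactants: 4 1,3,5-tris(tert-butyldimethylsilyloxy)-2-(3-methylbut-2-en-1-yl)benzene
Product: 5 (R)-3-[2,4,6-tris(tert-butyldimethylsilyloxy)benzyl]-2,2-dimethyloxirane
Conditions: 1,2:4,5-di-O-isopropylidene-β-D-erythro-2,3-hexodiulo-2,6-pyranose (D-fructose-derived Shi ketone, 30 mol %), Oxone (2KHSO5·KHSO4·K2SO4), K2CO3, Bu4NHSO4, MeCN–CH2(OMe)2, aq. Na2B4O7 buffer (pH 10.5), 0 °C
Reagents that add atoms: potassium peroxymonosulfate KHSO5, [K+].[O-]S(=O)(=O)OO
Why: In the Shi asymmetric epoxidation the dioxirane of the D-fructose-derived ketone attacks trisubstituted olefins through a spiro transition state from the face that gives the R epoxide, which fixes the later ring stereocentre.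

**Step 4**
Reactants: 5 (R)-3-[2,4,6-tris(tert-butyldimethylsilyloxy)benzyl]-2,2-dimethyloxirane
Product: 7 (S)-2-(2-hydroxypropan-2-yl)-2,3-dihydrobenzofuran-4,6-diol, via epoxy triol 6 (not isolated)
Conditions: TBAF, THF, 0 °C → rt (argon); AcOH quench
Reagents that add atoms: none
Why: Fluoride frees the phenolates, and one of the two equivalent ortho phenolates opens the epoxide at its less substituted carbon (5-exo-tet, SN2 with inversion), so the R epoxide carbon becomes (S)-C2 without any regiochemical choice on the ring.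

**Step 5**
Reactants: 7 (S)-2-(2-hydroxypropan-2-yl)-2,3-dihydrobenzofuran-4,6-diol
Product: 8 2-[(S)-4,6-bis(tert-butyldimethylsilyloxy)-2,3-dihydrobenzofuran-2-yl]propan-2-ol
Conditions: TBSCl (2.2 equiv), imidazole, DMF, 0 °C → rt
Reagents that add atoms: TBSCl, CC(C)(C)[Si](C)(C)Cl
Why: TBSCl with imidazole silylates the two phenols and leaves the tertiary alcohol free, and the bulky ethers shield C5 in the next step.

**Step 6**
Reactants: 8 2-[(S)-4,6-bis(tert-butyldimethylsilyloxy)-2,3-dihydrobenzofuran-2-yl]propan-2-ol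
Product: 9 2-[(S)-7-bromo-4,6-bis(tert-butyldimethylsilyloxy)-2,3-dihydrobenzofuran-2-yl]propan-2-ol
Conditions: NBS (1.0 equiv), CH2Cl2, −78 → 0 °C, dark
Reagents that add atoms: NBS, O=C1CCC(=O)N1Br
Why: In this electrophilic aromatic bromination C7 lies between the tied-back ring oxygen and one silyl ether and para to the C4 oxygen, whereas C5 is buried between two OTBS groups, which is the same bias that sends NBS to C8 of 5,7-dialkoxychromans, and no olefin is present yet.

**Step 7**
Reactants: 9 2-[(S)-7-bromo-4,6-bis(tert-butyldimethylsilyloxy)-2,3-dihydrobenzofuran-2-yl]propan-2-ol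
Product: 11 (S)-7-bromo-4,6-bis(tert-butyldimethylsilyloxy)-2-(prop-1-en-2-yl)-2,3-dihydrobenzofuran, via tertiary chlorosulfite 10 (not isolated)
Conditions: SOCl2, pyridine, 0 °C
Reagents that add atoms: none
Why: Pyridine-mediated E2 elimination of the tertiary chlorosulfite should take one of the six exposed methyl hydrogens rather than the hindered C2–H, which is the classical dehydration of 2-(2-hydroxypropan-2-yl)dihydrobenzofurans to their isopropenyl analogues and leaves C2 untouched.

**Step 8**
Reactants: 11 (S)-7-bromo-4,6-bis(tert-butyldimethylsilyloxy)-2-(prop-1-en-2-yl)-2,3-dihydrobenzofuran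
Product: 12 (S)-7-bromo-2-(prop-1-en-2-yl)-2,3-dihydrobenzofuran-4,6-diol
Conditions: TBAF, AcOH, THF, 0 °C
Reagents that add atoms: none
Why: Buffered fluoride cleaves aryl silyl ethers quickly and leaves the aryl bromide, the olefin and the allylic ring ether alone.

**Step 9**
Reactants: 12 (S)-7-bromo-2-(prop-1-en-2-yl)-2,3-dihydrobenzofuran-4,6-diol
Product: 13 (S)-7-bromo-2-(prop-1-en-2-yl)-4,6-bis(trimethylsilyloxy)-2,3-dihydrobenzofuran
Conditions: HMDS, THF, 70 °C; evaporation
Reagents that add atoms: hexamethyldisilazane, C[Si](C)(C)N[Si](C)(C)C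
Why: Heating phenols with HMDS gives the trimethylsilyl ethers with a volatile by-product only, so the residue can be used after evaporation.

**Step 10**
Reactants: 13 (S)-7-bromo-2-(prop-1-en-2-yl)-4,6-bis(trimethylsilyloxy)-2,3-dihydrobenzofuran
Product: 17 (S)-4-hydroxy-2-(prop-1-en-2-yl)-7-(trimethylsilyl)-2,3-dihydrobenzofuran-6-yl trifluoromethanesulfonate, via C7 aryllithium 14 (not isolated), via lithium O6 phenolate 15 (not isolated), via O4 silyl ether triflate 16 (not isolated)
Conditions: n-BuLi, THF, −78 °C; Tf2O, −78 °C; aq. NaHCO3; then K2CO3 (cat.), MeOH, 0 °C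
Reagents that add atoms: triflic anhydride, O=S(=O)(OS(=O)(=O)C(F)(F)F)C(F)(F)F
Why: Bromine–lithium exchange at C7 triggers the retro-Brook 1,3-shift of silicon from O6 to C7, which only the ortho silyl ether can undergo, so only O6 is freed and triflated and the bromine position tells the two phenols apart, after which methanolysis removes the labile O4 silyl group (the standard route from ortho-bromophenols to ortho-silylaryl triflates).

**Step 11**
Reactants: 17 (S)-4-hydroxy-2-(prop-1-en-2-yl)-7-(trimethylsilyl)-2,3-dihydrobenzofuran-6-yl trifluoromethanesulfonate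
Product: 18 (S)-4-(methoxymethoxy)-2-(prop-1-en-2-yl)-7-(trimethylsilyl)-2,3-dihydrobenzofuran-6-yl trifluoromethanesulfonate
Conditions: MOMCl, iPr2NEt, CH2Cl2, 0 °C → rt
Reagents that add atoms: chloromethyl methyl ether, COCCl
Why: O-alkylation of the free C4 phenol gives an acetal that is inert to fluoride and carboxylate, whereas a silyl ether or a free phenol would release a competing nucleophile in the aryne step.

**Step 12**
Reactants: 18 (S)-4-(methoxymethoxy)-2-(prop-1-en-2-yl)-7-(trimethylsilyl)-2,3-dihydrobenzofuran-6-yl trifluoromethanesulfonate; 19 (S)-2-methylbutanoic acid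
Product: 23 (S)-1-[(S)-6-hydroxy-4-(methoxymethoxy)-2-(prop-1-en-2-yl)-2,3-dihydrobenzofuran-7-yl]-2-methylbutan-1-one, via caesium carboxylate 20 (not isolated), via C6–C7 aryne 21 (not isolated), via C7 aryl anion ester 22 (not isolated)
Conditions: 19, CsF (4 equiv), THF, rt, 30 min; then 18, 125 °C, sealed tube
Reagents that add atoms: none
Why: Fluoride attacks the C7 silicon of 18 and triflate leaves from C6 to give aryne 21, carboxylate 20 adds through oxygen at C6, and the C7 carbanion of 22 attacks its own ester carbonyl through a four-membered transition state that collapses to the phenolate of 23, so the C6–O and C7–C(=O) bonds form in one operation. The closest known reaction type is Kobayashi aryne generation followed by formal insertion of the aryne into the O–acyl bond of a carboxylic acid, an established route to ortho-hydroxyaryl ketones. No ring is closed and no stereocentre is created. The step needs regioselective addition, and this is secured because the inductively withdrawing O1 on C7a and the angle distortion from the fused five-membered ring make C6 the more electrophilic aryne carbon and place the charge on C7, as in 3-alkoxyarynes and 6,7-indolynes. The acyl shift must also outrun protonation of 22, which is why the acid is converted into 20 beforehand and the reaction is run hot in poorly solvating THF. C2 is remote, and the acid stereocentre should hold because fluoride cannot enolise a carboxylate and the product rests as a conjugated phenolate whose ketone is a poor carbon acid.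

**Step 13**
Reactants: 23 (S)-1-[(S)-6-hydroxy-4-(methoxymethoxy)-2-(prop-1-en-2-yl)-2,3-dihydrobenzofuran-7-yl]-2-methylbutan-1-one
Product: 24 (S)-1-[(S)-4,6-dihydroxy-2-(prop-1-en-2-yl)-2,3-dihydrobenzofuran-7-yl]-2-methylbutan-1-one
Conditions: HCl (cat.), MeOH, 40 °C
Reagents that add atoms: none
Why: Acid-catalysed transacetalisation of a phenolic MOM ether in methanol is mild enough for a 1,1-disubstituted olefin and should not enolise the hindered, hydrogen-bonded ketone.

**Step 14**
Reactants: 25 pentan-3-one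
Product: 26 3-(trimethylsilyloxy)pent-2-ene (mainly Z)
Conditions: TMSOTf, Et3N, CH2Cl2, 0 °C
Reagents that add atoms: trimethylsilyl triflate, C[Si](C)(C)OS(=O)(=O)C(F)(F)F
Why: Soft enolisation of the symmetric ketone gives the silyl enol ether without a regiochemical question.

**Step 15**
Reactants: 26 3-(trimethylsilyloxy)pent-2-ene; 27 malonyl dichloride
Product: 29 6-ethyl-4-hydroxy-5-methyl-2H-pyran-2-one, via diketo acid chloride 28 (not isolated)
Conditions: Et2O, −78 °C → rt
Reagents that add atoms: none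
Why: C-acylation of the silyl enol ether by one acid chloride group, then O-acylation of the enolised ketone by the other (6-exo-trig lactonisation), closes the pyrone ring in a known one-pot synthesis of 5,6-disubstituted 4-hydroxy-2-pyrones.

**Step 16**
Reactants: 24 (S)-1-[(S)-4,6-dihydroxy-2-(prop-1-en-2-yl)-2,3-dihydrobenzofuran-7-yl]-2-methylbutan-1-one; 29 6-ethyl-4-hydroxy-5-methyl-2H-pyran-2-one; 30 formaldehyde (as paraformaldehyde)
Product: 32 3-{[(S)-4,6-dihydroxy-7-[(S)-2-methylbutanoyl]-2-(prop-1-en-2-yl)-2,3-dihydrobenzofuran-5-yl]methyl}-6-ethyl-4-hydroxy-5-methyl-2H-pyran-2-one, via methylene pyrandione 31 (not isolated)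
Conditions: ethylenediammonium diacetate (20 mol %), CHCl3, 40 °C; 29 added slowly
Reagents that add atoms: none
Why: Knoevenagel condensation of 29 with formaldehyde gives the strong Michael acceptor 31, which is captured by C5, the only free and doubly hydroxyl-activated ring carbon of 24 (three-component methylene bridging known for acylphloroglucinols and 4-hydroxy-2-pyrones), while both stereocentres are spectators.

**Compound list**
1 | phloroglucinol | Oc1cc(O)cc(O)c1 | starting material
2 | prenyl bromide | CC(C)=CCBr | starting material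
3 | 2-(3-methylbut-2-en-1-yl)benzene-1,3,5-triol | CC(C)=CCc1c(O)cc(O)cc1O | intermediate
4 | 1,3,5-tris(tert-butyldimethylsilyloxy)-2-(3-methylbut-2-en-1-yl)benzene | CC(C)=CCc1c(O[Si](C)(C)C(C)(C)C)cc(O[Si](C)(C)C(C)(C)C)cc1O[Si](C)(C)C(C)(C)C | intermediate
5 | (R)-3-[2,4,6-tris(tert-butyldimethylsilyloxy)benzyl]-2,2-dimethyloxirane | CC1(C)O[C@@H]1Cc1c(O[Si](C)(C)C(C)(C)C)cc(O[Si](C)(C)C(C)(C)C)cc1O[Si](C)(C)C(C)(C)C | intermediate
6 | (R)-2-[(3,3-dimethyloxiran-2-yl)methyl]benzene-1,3,5-triol (present as phenolate, not isolated) | CC1(C)O[C@@H]1Cc1c(O)cc(O)cc1O | intermediate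
7 | (S)-2-(2-hydroxypropan-2-yl)-2,3-dihydrobenzofuran-4,6-diol | CC(C)(O)[C@@H]1Cc2c(O)cc(O)cc2O1 | intermediate
8 | 2-[(S)-4,6-bis(tert-butyldimethylsilyloxy)-2,3-dihydrobenzofuran-2-yl]propan-2-ol | CC(C)(O)[C@@H]1Cc2c(O[Si](C)(C)C(C)(C)C)cc(O[Si](C)(C)C(C)(C)C)cc2O1 | intermediate
9 | 2-[(S)-7-bromo-4,6-bis(tert-butyldimethylsilyloxy)-2,3-dihydrobenzofuran-2-yl]propan-2-ol | CC(C)(O)[C@@H]1Cc2c(O[Si](C)(C)C(C)(C)C)cc(O[Si](C)(C)C(C)(C)C)c(Br)c2O1 | intermediate
10 | chlorosulfite of 9 (not isolated) | CC(C)(OS(=O)Cl)[C@@H]1Cc2c(O[Si](C)(C)C(C)(C)C)cc(O[Si](C)(C)C(C)(C)C)c(Br)c2O1 | intermediate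
11 | (S)-7-bromo-4,6-bis(tert-butyldimethylsilyloxy)-2-(prop-1-en-2-yl)-2,3-dihydrobenzofuran | C=C(C)[C@@H]1Cc2c(O[Si](C)(C)C(C)(C)C)cc(O[Si](C)(C)C(C)(C)C)c(Br)c2O1 | intermediate
12 | (S)-7-bromo-2-(prop-1-en-2-yl)-2,3-dihydrobenzofuran-4,6-diol | C=C(C)[C@@H]1Cc2c(O)cc(O)c(Br)c2O1 | intermediate
13 | (S)-7-bromo-2-(prop-1-en-2-yl)-4,6-bis(trimethylsilyloxy)-2,3-dihydrobenzofuran | C=C(C)[C@@H]1Cc2c(O[Si](C)(C)C)cc(O[Si](C)(C)C)c(Br)c2O1 | intermediate
14 | (S)-7-lithio-2-(prop-1-en-2-yl)-4,6-bis(trimethylsilyloxy)-2,3-dihydrobenzofuran (not isolated) | C=C(C)[C@@H]1Cc2c(O[Si](C)(C)C)cc(O[Si](C)(C)C)c([Li])c2O1 | intermediate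
15 | lithium (S)-2-(prop-1-en-2-yl)-7-(trimethylsilyl)-4-(trimethylsilyloxy)-2,3-dihydrobenzofuran-6-olate (not isolated) | C=C(C)[C@@H]1Cc2c(O[Si](C)(C)C)cc([O-])c([Si](C)(C)C)c2O1.[Li+] | intermediate
16 | (S)-2-(prop-1-en-2-yl)-7-(trimethylsilyl)-4-(trimethylsilyloxy)-2,3-dihydrobenzofuran-6-yl trifluoromethanesulfonate (not isolated) | C=C(C)[C@@H]1Cc2c(O[Si](C)(C)C)cc(OS(=O)(=O)C(F)(F)F)c([Si](C)(C)C)c2O1 | intermediate
17 | (S)-4-hydroxy-2-(prop-1-en-2-yl)-7-(trimethylsilyl)-2,3-dihydrobenzofuran-6-yl trifluoromethanesulfonate | C=C(C)[C@@H]1Cc2c(O)cc(OS(=O)(=O)C(F)(F)F)c([Si](C)(C)C)c2O1 | intermediate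
18 | (S)-4-(methoxymethoxy)-2-(prop-1-en-2-yl)-7-(trimethylsilyl)-2,3-dihydrobenzofuran-6-yl trifluoromethanesulfonate | C=C(C)[C@@H]1Cc2c(OCOC)cc(OS(=O)(=O)C(F)(F)F)c([Si](C)(C)C)c2O1 | intermediate
19 | (S)-2-methylbutanoic acid | CC[C@H](C)C(=O)O | starting material
20 | caesium (S)-2-methylbutanoate (not isolated) | CC[C@H](C)C(=O)[O-].[Cs+] | intermediate
21 | (S)-6,7-didehydro-4-(methoxymethoxy)-2-(prop-1-en-2-yl)-2,3-dihydrobenzofuran, the C6–C7 aryne (not isolated) | C=C(C)[C@@H]1CC2=C(O1)C#CC=C2OCOC | intermediate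
22 | caesium salt of the C7 carbanion of (S)-4-(methoxymethoxy)-2-(prop-1-en-2-yl)-2,3-dihydrobenzofuran-6-yl (S)-2-methylbutanoate (not isolated) | C=C(C)[C@@H]1Cc2c(OCOC)cc(OC(=O)[C@@H](C)CC)[c-]c2O1.[Cs+] | intermediate
23 | (S)-1-[(S)-6-hydroxy-4-(methoxymethoxy)-2-(prop-1-en-2-yl)-2,3-dihydrobenzofuran-7-yl]-2-methylbutan-1-one | C=C(C)[C@@H]1Cc2c(OCOC)cc(O)c(C(=O)[C@@H](C)CC)c2O1 | intermediate
24 | (S)-1-[(S)-4,6-dihydroxy-2-(prop-1-en-2-yl)-2,3-dihydrobenzofuran-7-yl]-2-methylbutan-1-one | C=C(C)[C@@H]1Cc2c(O)cc(O)c(C(=O)[C@@H](C)CC)c2O1 | intermediate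
25 | pentan-3-one | CCC(=O)CC | starting material
26 | 3-(trimethylsilyloxy)pent-2-ene (mainly Z) | C/C=C(/CC)O[Si](C)(C)C | intermediate
27 | malonyl dichloride | O=C(Cl)CC(=O)Cl | starting material
28 | 4-methyl-3,5-dioxoheptanoyl chloride (not isolated) | CCC(=O)C(C)C(=O)CC(=O)Cl | intermediate
29 | 6-ethyl-4-hydroxy-5-methyl-2H-pyran-2-one | CCc1oc(=O)cc(O)c1C | intermediate
30 | formaldehyde (used as paraformaldehyde) | C=O | starting material
31 | 6-ethyl-5-methyl-3-methylidene-2H-pyran-2,4(3H)-dione (not isolated) | C=C1C(=O)OC(CC)=C(C)C1=O | intermediate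
32 | 3-{[(S)-4,6-dihydroxy-7-[(S)-2-methylbutanoyl]-2-(prop-1-en-2-yl)-2,3-dihydrobenzofuran-5-yl]methyl}-6-ethyl-4-hydroxy-5-methyl-2H-pyran-2-one | C=C(C)[C@@H]1Cc2c(O)c(Cc3c(O)c(C)c(CC)oc3=O)c(O)c(C(=O)[C@@H](C)CC)c2O1 | target

Total step count: 16
Longest linear sequence: 14 steps (steps 1–13 and 16)

**Steps most likely to fail**

1. Step 12. Three processes may compete with the planned course:
   - The aryl anion may be protonated before the acyl group migrates, which stops the reaction at simple O-arylation.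
   - The product phenolate may add to a second aryne.
   - Long heating with a basic fluoride may erode the side-chain configuration.

   The fallback replaces the aryne by a polar aryl-metal acylation. It sets out from 12 and returns at 24. Both phenols of 12 are alkylated with MOMCl and iPr2NEt to give the bis(methoxymethyl) ether F1. Acid 19 is converted by a standard amide coupling with MeNHOMe·HCl into the Weinreb amide F2. Treatment of F1 with n-BuLi in THF at −78 °C gives the aryllithium F3, which adds to F2 to give the ketone F4. HCl in MeOH then removes both acetals and gives 24.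

2. Step 7. The elimination may run toward C2–H, which destroys the stereocentre and leads on to the aromatic benzofuran. Alternatively the tertiary centre may ionise with participation of the aryl ether oxygen and ring expansion to a chroman.

   The fallback forms the isopropenyl group and the ring in one act and needs no dehydration. It sets out from 4 and returns at 11.
   - Allylic hydroxylation of 4 with SeO2 (cat.) and t-BuOOH gives the (E)-allylic alcohol F5.
   - ClCO2Me with pyridine gives the methyl carbonate F6.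
   - Buffered TBAF gives the triol carbonate F7.
   - Asymmetric allylic O-alkylation with zerovalent palladium follows: Pd2(dba)3·CHCl3, (S,S)-N,N'-(cyclohexane-1,2-diyl)bis[2-(diphenylphosphino)benzamide] (Trost ligand), AcOH, CH2Cl2. This ligand enantiomer is the one expected to give S and is to be confirmed by correlation with 11. The reaction closes the ring to the isopropenyl diol F8.
   - TBSCl with imidazole gives the bis-silyl ether F9.
   - NBS at −78 °C, where the activated arene should outpace the olefin, gives 11.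

3. Step 16. Self-coupling of either partner through formaldehyde may compete with the cross-coupling, and the methide may be consumed by cycloaddition to the olefin.

   The fallback separates the two C–C bond formations. It sets out from 24 and returns at 32. Dimethylmethyleneammonium iodide (CH2=NMe2+ I−) in CH2Cl2 aminomethylates C5 to give the Mannich base F10. Heating F10 with 29 in dioxane expels the amine and gives the ortho-quinone methide F11, which the pyrone captures at C3 to give 32.

**Further compounds**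
F1 | step 12 | (S)-7-bromo-4,6-bis(methoxymethoxy)-2-(prop-1-en-2-yl)-2,3-dihydrobenzofuran | C=C(C)[C@@H]1Cc2c(OCOC)cc(OCOC)c(Br)c2O1
F2 | step 12 | (S)-N-methoxy-N,2-dimethylbutanamide | CC[C@H](C)C(=O)N(C)OC
F3 | step 12 | (S)-7-lithio-4,6-bis(methoxymethoxy)-2-(prop-1-en-2-yl)-2,3-dihydrobenzofuran | C=C(C)[C@@H]1Cc2c(OCOC)cc(OCOC)c([Li])c2O1
F4 | step 12 | (S)-1-[(S)-4,6-bis(methoxymethoxy)-2-(prop-1-en-2-yl)-2,3-dihydrobenzofuran-7-yl]-2-methylbutan-1-one | C=C(C)[C@@H]1Cc2c(OCOC)cc(OCOC)c(C(=O)[C@@H](C)CC)c2O1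
F5 | step 7 | (E)-2-methyl-4-[2,4,6-tris(tert-butyldimethylsilyloxy)phenyl]but-2-en-1-ol | OC/C(C)=C/Cc1c(O[Si](C)(C)C(C)(C)C)cc(O[Si](C)(C)C(C)(C)C)cc1O[Si](C)(C)C(C)(C)C
F6 | step 7 | methyl (E)-2-methyl-4-[2,4,6-tris(tert-butyldimethylsilyloxy)phenyl]but-2-en-1-yl carbonate | COC(=O)OC/C(C)=C/Cc1c(O[Si](C)(C)C(C)(C)C)cc(O[Si](C)(C)C(C)(C)C)cc1O[Si](C)(C)C(C)(C)C
F7 | step 7 | methyl (E)-2-methyl-4-(2,4,6-trihydroxyphenyl)but-2-en-1-yl carbonate | COC(=O)OC/C(C)=C/Cc1c(O)cc(O)cc1O
F8 | step 7 | (S)-2-(prop-1-en-2-yl)-2,3-dihydrobenzofuran-4,6-diol | C=C(C)[C@@H]1Cc2c(O)cc(O)cc2O1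
F9 | step 7 | (S)-4,6-bis(tert-butyldimethylsilyloxy)-2-(prop-1-en-2-yl)-2,3-dihydrobenzofuran | C=C(C)[C@@H]1Cc2c(O[Si](C)(C)C(C)(C)C)cc(O[Si](C)(C)C(C)(C)C)cc2O1
F10 | step 16 | (S)-1-[(S)-5-[(dimethylamino)methyl]-4,6-dihydroxy-2-(prop-1-en-2-yl)-2,3-dihydrobenzofuran-7-yl]-2-methylbutan-1-one | C=C(C)[C@@H]1Cc2c(O)c(CN(C)C)c(O)c(C(=O)[C@@H](C)CC)c2O1
F11 | step 16 | (S)-6-hydroxy-7-[(S)-2-methylbutanoyl]-5-methylidene-2-(prop-1-en-2-yl)-2,3-dihydrobenzofuran-4(5H)-one | C=C(C)[C@@H]1CC2=C(O1)C(C(=O)[C@@H](C)CC)=C(O)C(=C)C2=O
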